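(The readings are calculated with made-up constants; scatter was added.)

A straight stretch in a substrate curve is a trap: it tempts one to extend it down to zero and to expect the target to climb until then.

common to all: substrate 0.47 M

| charge | reagent in the second phase | remark | time | volume of the second phase over the first |
|---|---|---|---|---|
| midnight | 4 equiv | the very flask that is asked about, followed so far |  |  |
| noon | 8 equiv | run made earlier |  |  |
| flask | 4.00 equiv |  | 1.0 h | 2.0 |

| run | time / min | target / % | substrate / % |
|---|---|---|---|
| midnight | 0.417 | 3.0 | 97.6 |
| midnight | 0.667 | 5.4 | 94.7 |
| midnight | 0.833 | 7.1 | 91.8 |
| midnight | 1.33 | 14.0 | 86.4 |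
| midnight | 2.00 | 19.4 | 75.9 |
| midnight | 3.00 | 28.1 | 65.4 |
| midnight | 5.00 | 35.3 | 47.1 |
| noon | 3.00 | 40.3 | 39.1 |
| noon | 5.00 | 37.8 | 15.7 |
| noon | 8.00 | 16.5 | 5.2 |
| noon | 12.0 | 2.5 | 0.5 |
| noon | 20.0 | 0 | 0.4 |
| noon | 30.0 | 0 | 0 |
| noon | 40.0 | 0 | 0.5 |

(each reading ± 1 percentage point)

- when, up to 1.0 h, the flask holds most target
- the amount of target, in percent of the substrate charged, at that time
- earliest time at which at least nineteen twentieths of that best amount are there
- latest time at which they still are

- in the second phase: reagent in the second phase; everything else is in the first
- charges count per volume of the first phase; a concentration in a rate is the amount of a species over the volume of its own phase; every rate counts per litre of the first phase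
- the earlier runs hold the two phases in the same ratio of volumes as the flask asked about

Two chemists argue over the midnight flask. The second chemist draws the line. Up to the last reading, at 5.00 min, the substrate falls by a fraction of its charge of 0.106 min⁻¹. She reads this as a fixed supply of reagent across the phases. On her view substrate reaches zero at 9.45 min, and the target peaks there. Her line suits the early readings: at 1.33 min it gives 85.9% against a reading of 86.4%.

The first chemist treats the decay as pseudo-first-order. She defines the substrate life 6.64 min, the time in which substrate falls by a factor e, read from that last reading. Her curve gives 81.9% at 1.33 min, so she concedes the first minutes to the line. But suppose target is used up with the same life as substrate. Then target equals substrate times elapsed lives, which is 35.5% at 5.00 min, and the reading is 35.3%.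

The noon run speaks for her too. Its life is 2.70 min, and its highest reading, 40.3%, stands at 3.00 min. Target reads lower at 5.00 min, 37.8%, with substrate still at 15.7%.

I side with the first chemist. I reckon the peak of the midnight flask at one life, 0.111 h, with target at 36.8%. Expanding the curve around the peak puts the asked window 0.316 of a life either side, from 0.0759 h to 0.146 h.

The forecast gives 36.5% at 0.105 h and a window from 0.077 h to 0.145 h, holding that “Reagent depletion and the acceleration partly offset each other”.

The flask gives 36.8% at 0.117 h, with a window from 0.0858 h to 0.152 h. In this flask the best time comes earlier than the line's zero, with substrate still at 29.3%.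

    reagent in the reaction phase ⇌ reagent in the second phase, rate k1*([reagent in the reaction phase] - [reagent in the second phase]/K1) per volume of the first phase (partition coefficient = 1.20, kL = 0.00170 s⁻¹)
    substrate + reagent in the reaction phase → target (k = 0.0810 L mol⁻¹ s⁻¹)
    reagent in the reaction phase + target → over-reacted product (k = 0.0420 L mol⁻¹ s⁻¹)
    target ⇌ isomer of the product (K = 0.800, k = 0.00240 s⁻¹)

The best time of this flask lies 1.05 lives out. A neighbouring flask has the same charges but is read at 25 min, which is 3.75 lives. The reckoning therefore puts the peak inside that run, and it leaves 8.79% of target at the reading. The neighbouring flask reaches 36.8% on its way. At its reading it holds 3.49% of target, less than reckoned, beside 8.45% of isomer of the product and 88.1% of over-reacted product.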